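Readings and results are simulated with constants of no real substance; the scatter is artificial.

**Long feed.** 20 h is how long Z goes into Thursday's flask, with D in from the start, so my question was whether D lasts that long.

| flask | Z | D | remark | time |
|---|---|---|---|---|
| epsilon | 0.010 M | 0.040 M | run made earlier |  |
| alpha | 0.010 M | 0.056 M | run made earlier |  |
| delta | 0.010 M | 0.088 M | run made earlier |  |
| Thursday's | 0.010 M (fed, over 20 h) | 0.0400 M | all else is in the flask from the start; the feed brings no volume worth counting | 30 h |
| Wednesday's | 0.010 M | 0.0400 M (fed, over 20 h) | all else is in the flask from the start; the feed brings no volume worth counting | 30 h |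
| Monday's | 0.010 M | 0.0400 M | everything together at the start | 30 h |

| run | time / h | X / % |
|---|---|---|
| epsilon | 1.00 | 23.1 |
| epsilon | 3.00 | 48.6 |
| epsilon | 5.00 | 61.4 |
| epsilon | 8.00 | 71.7 |
| epsilon | 10.0 | 74.0 |
| epsilon | 15.0 | 77.8 |
| epsilon | 20.0 | 80.5 |
| alpha | 1.50 | 40.5 |
| alpha | 5.00 | 73.7 |
| alpha | 8.00 | 82.5 |
| alpha | 12.0 | 86.3 |
| alpha | 20.0 | 89.1 |
| alpha | 25.0 | 88.9 |
| alpha | 30.0 | 88.1 |
| delta | 1.50 | 55.7 |
| delta | 5.00 | 87.2 |
| delta | 8.00 | 91.8 |
| delta | 12.0 | 95.0 |
| delta | 20.0 | 93.9 |
| delta | 25.0 | 93.9 |
| delta | 30.0 | 93.7 |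

(each reading ± 0.5 percentage points)

1. the flask that comes out highest in amount of X, in percent of the Z charged, or "all alike" when all lie within 1.5 percentage points (Thursday's / Wednesday's / Monday's / all alike)
2. X at the end, in percent of the Z charged, Thursday's
3. X at the end, in percent of the Z charged, Wednesday's
4. X at the end, in percent of the Z charged, Monday's



**Bench rule.** In Thursday's recipe D's charge stands at 4.00 times Z's, so the bench rule holds D constant and lets Z fall pseudo-first-order. In alpha, the rate constant of Z read 0.346 h⁻¹ up to the first reading and 0.233 h⁻¹ up to the second. I allowed 7.23% of D's charge for X made, and the remaining fall, over 2.50 h, gave a reading of D's lifetime, 7.82 h. Scaled to Thursday's charge, the constant at full D is 0.272 h⁻¹, and with D held there the rule promises 98.8% of X. But the feed lasts 2.56 lifetimes of D, so Thursday's flask lies past the rule's border.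

**Break-even arrival.** I therefore reckoned the reach, 2.13, the Z lifetimes that D's whole charge holds in store. Z entering when a fraction of D's charge stands meets the reach times that fraction, and half of it converts where this product equals ln(2), at a fraction of 32.6%. That moment, 8.78 h into the feed, is the break-even arrival. Z entering at the start meets more, and later arrivals meet less, so I took the share fed by then as Thursday's X: 43.9%. Monday's repeats epsilon, which last read 80.5%, so I put Monday's above Thursday's.

**The forecast.** The forecast named Monday's highest, with 81% for Monday's, 77.5% for Wednesday's and 41% for Thursday's, where “Z fed late meets D that has largely decayed”.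

**The flasks.** Monday's came out highest at 80.5%, with Wednesday's at 72.0%. Thursday's gave 45.9%, 2 percentage points from my share, with 41% of its Z still standing.

    Z → L (k = 2.05 × 10⁻⁴ min⁻¹)
    D → G (k = 0.00170 min⁻¹)
    X → E (k = 2.38 × 10⁻⁵ min⁻¹)
    Z + D → X (k = 0.118 M⁻¹ min⁻¹)

**The neighbour.** Thursday's neighbour, charged with 0.068 M of D, moves the break-even arrival by 4.15 h to 12.9 h, a share of 64.5%. That flask gave 61.8% of X, with 27.5% of Z left.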